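## Retrosynthetic overview
- Sauriol B comes from global hydrogenolysis of its tris-benzyl ether; no ring is formed anywhere, since both arene rings are bought as aryl bromides.
- The two ArCH2–CH bonds are cut, giving two different aryl Grignard reagents and one C2-symmetric (2S,3S)-2,3-dimethylbutane-1,4-diyl ditosylate, coupled one end at a time under copper catalysis.
- The ditosylate comes from (2S,3S)-2,3-dimethylbutane-1,4-diol, made by reducing a syn-2,3-dimethylsuccinate.
- That succinate is made in one step: an Evans enolate is alkylated with ethyl L-lactate triflate (auxiliary control at one centre, SN2 inversion at the other).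
- The aryl bromides come from 4-bromo-2,6-dimethoxyphenol (benzylation) and 5-bromo-o-vanillin (Dakin oxidation, benzylation).

Assumption: ethyl (S)-2-(trifluoromethylsulfonyloxy)propanoate (ethyl L-lactate triflate) is taken as a catalogue compound.

## Route

Step 1
Reactants: 1 (R)-4-benzyl-3-propionyloxazolidin-2-one; 2 ethyl (S)-2-(trifluoromethylsulfonyloxy)propanoate
Product: 4 ethyl (2S,3S)-4-[(R)-4-benzyl-2-oxooxazolidin-3-yl]-2,3-dimethyl-4-oxobutanoate, via sodium Z-enolate 3 (not isolated)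
Conditions: NaHMDS (1.05 equiv), THF, −78 °C; then 2 (1.2 equiv), −78 → −30 °C
Reagents that add atoms: none
Why: Evans asymmetric alkylation: the chelated Z-enolate is attacked anti to the auxiliary benzyl group (imide α-carbon S), and the α-triflyloxy ester reacts by SN2 inversion (former lactate carbon S by CIP), giving the syn-dimethylsuccinate.

Step 2
Reactants: 4 ethyl (2S,3S)-4-[(R)-4-benzyl-2-oxooxazolidin-3-yl]-2,3-dimethyl-4-oxobutanoate
Product: 5 (2S,3S)-2,3-dimethylbutane-1,4-diol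
Conditions: LiBH4 (3 equiv), MeOH, THF, 0 °C → rt
Reagents that add atoms: none
Why: Borohydride reduction converts both the N-acyl oxazolidinone (reductive auxiliary cleavage) and the ethyl ester into primary alcohols under non-epimerising conditions.

Step 3
Reactants: 5 (2S,3S)-2,3-dimethylbutane-1,4-diol
Product: 6 (2S,3S)-2,3-dimethylbutane-1,4-diyl bis(4-methylbenzenesulfonate)
Conditions: TsCl (2.5 equiv), pyridine, 0 °C
Reagents that add atoms: p-toluenesulfonyl chloride, Cc1ccc(cc1)S(Cl)(=O)=O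
Why: O-sulfonylation of both primary alcohols; cold conditions and excess TsCl outrun cyclisation to the tetrahydrofuran, and no stereocentre is touched.

Step 4
Reactants: 7 4-bromo-2,6-dimethoxyphenol
Product: 8 2-(benzyloxy)-5-bromo-1,3-dimethoxybenzene
Conditions: BnBr, K2CO3, DMF, 60 °C
Reagents that add atoms: benzyl bromide, BrCc1ccccc1
Why: Williamson ether synthesis masks the phenol so the aryl bromide can be turned into a Grignard reagent.

Step 5
Reactants: 6 (2S,3S)-2,3-dimethylbutane-1,4-diyl bis(4-methylbenzenesulfonate); 8 2-(benzyloxy)-5-bromo-1,3-dimethoxybenzene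
Product: 10 (2S,3R)-4-[4-(benzyloxy)-3,5-dimethoxyphenyl]-2,3-dimethylbutyl 4-methylbenzenesulfonate, via aryl Grignard reagent 9 (not isolated)
Conditions: 8, Mg, THF, reflux; then added slowly to 6 (3 equiv), Li2CuCl4 (5 mol %), THF, −20 °C → rt; excess 6 recovered
Reagents that add atoms: none
Why: Kochi-type copper-catalysed Grignard–alkyl tosylate coupling at a primary carbon; the two ends of C2-symmetric 6 are identical, so mono-substitution (favoured by excess 6) gives one compound, and the descriptor change S → R at C3 is only a CIP priority effect.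

Step 6
Reactants: 11 5-bromo-2-hydroxy-3-methoxybenzaldehyde
Product: 13 5-bromo-3-methoxybenzene-1,2-diol, via aryl formate 12 (not isolated)
Conditions: 30% H2O2, aq NaOH, THF, 0 °C → rt, N2; then aq HCl
Reagents that add atoms: hydrogen peroxide, OO
Why: Dakin oxidation: hydroperoxide adds to the ortho-hydroxy aldehyde, the aryl group migrates to oxygen, and the formate is hydrolysed in situ to the catechol.

Step 7
Reactants: 13 5-bromo-3-methoxybenzene-1,2-diol
Product: 14 1,2-bis(benzyloxy)-5-bromo-3-methoxybenzene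
Conditions: BnBr (2.5 equiv), K2CO3, DMF, 60 °C, N2
Reagents that add atoms: benzyl bromide, BrCc1ccccc1
Why: Double Williamson ether synthesis protects the catechol as benzyl ethers that survive the Grignard step and leave in the final hydrogenolysis.

Step 8
Reactants: 10 (2S,3R)-4-[4-(benzyloxy)-3,5-dimethoxyphenyl]-2,3-dimethylbutyl 4-methylbenzenesulfonate; 14 1,2-bis(benzyloxy)-5-bromo-3-methoxybenzene
Product: 16 1,2-bis(benzyloxy)-5-[(2R,3R)-4-(4-(benzyloxy)-3,5-dimethoxyphenyl)-2,3-dimethylbutyl]-3-methoxybenzene, via aryl Grignard reagent 15 (not isolated)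
Conditions: 14, Mg, THF, reflux; then 10, Li2CuCl4 (10 mol %), THF, 0 °C → rt
Reagents that add atoms: none
Why: A second Kochi-type copper-catalysed C(sp2)–C(sp3) coupling displaces the remaining primary tosylate; both stereocentres are remote from the reacting carbon and are retained (R,R by CIP).

Step 9
Reactants: 16 1,2-bis(benzyloxy)-5-[(2R,3R)-4-(4-(benzyloxy)-3,5-dimethoxyphenyl)-2,3-dimethylbutyl]-3-methoxybenzene
Product: 17 Sauriol B, 5-[(2R,3R)-4-(4-hydroxy-3,5-dimethoxyphenyl)-2,3-dimethylbutyl]-3-methoxybenzene-1,2-diol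
Conditions: H2 (1 atm), 10% Pd/C, EtOAc/MeOH, rt
Reagents that add atoms: none
Why: Catalytic hydrogenolysis cleaves the three benzyl aryl ethers while methyl ethers, the alkyl chain and both stereocentres are inert.

## Compound list
1 | (R)-4-benzyl-3-propionyloxazolidin-2-one | CCC(=O)N1[C@H](Cc2ccccc2)COC1=O | starting material
2 | ethyl (S)-2-(trifluoromethylsulfonyloxy)propanoate | CCOC(=O)[C@H](C)OS(=O)(=O)C(F)(F)F | starting material
3 | sodium (Z)-enolate of 1, formed in the flask | C/C=C(\[O-])N1[C@H](Cc2ccccc2)COC1=O.[Na+] | intermediate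
4 | ethyl (2S,3S)-4-[(R)-4-benzyl-2-oxooxazolidin-3-yl]-2,3-dimethyl-4-oxobutanoate | CCOC(=O)[C@@H](C)[C@H](C)C(=O)N1[C@H](Cc2ccccc2)COC1=O | intermediate
5 | (2S,3S)-2,3-dimethylbutane-1,4-diol | OC[C@@H](C)[C@H](C)CO | intermediate
6 | (2S,3S)-2,3-dimethylbutane-1,4-diyl bis(4-methylbenzenesulfonate) | Cc1ccc(cc1)S(=O)(=O)OC[C@@H](C)[C@H](C)COS(=O)(=O)c1ccc(C)cc1 | intermediate
7 | 4-bromo-2,6-dimethoxyphenol | COc1cc(Br)cc(OC)c1O | starting material
8 | 2-(benzyloxy)-5-bromo-1,3-dimethoxybenzene | COc1cc(Br)cc(OC)c1OCc1ccccc1 | intermediate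
9 | [4-(benzyloxy)-3,5-dimethoxyphenyl]magnesium bromide, formed in the flask | COc1cc([Mg]Br)cc(OC)c1OCc1ccccc1 | intermediate
10 | (2S,3R)-4-[4-(benzyloxy)-3,5-dimethoxyphenyl]-2,3-dimethylbutyl 4-methylbenzenesulfonate | Cc1ccc(cc1)S(=O)(=O)OC[C@@H](C)[C@H](C)Cc1cc(OC)c(OCc2ccccc2)c(OC)c1 | intermediate
11 | 5-bromo-2-hydroxy-3-methoxybenzaldehyde | COc1cc(Br)cc(C=O)c1O | starting material
12 | 5-bromo-2-hydroxy-3-methoxyphenyl formate, formed in the flask | COc1cc(Br)cc(OC=O)c1O | intermediate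
13 | 5-bromo-3-methoxybenzene-1,2-diol | COc1cc(Br)cc(O)c1O | intermediate
14 | 1,2-bis(benzyloxy)-5-bromo-3-methoxybenzene | COc1cc(Br)cc(OCc2ccccc2)c1OCc1ccccc1 | intermediate
15 | [3,4-bis(benzyloxy)-5-methoxyphenyl]magnesium bromide, formed in the flask | COc1cc([Mg]Br)cc(OCc2ccccc2)c1OCc1ccccc1 | intermediate
16 | 1,2-bis(benzyloxy)-5-[(2R,3R)-4-(4-(benzyloxy)-3,5-dimethoxyphenyl)-2,3-dimethylbutyl]-3-methoxybenzene | COc1cc(C[C@@H](C)[C@H](C)Cc2cc(OC)c(OCc3ccccc3)c(OC)c2)cc(OCc2ccccc2)c1OCc1ccccc1 | intermediate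
17 | Sauriol B, 5-[(2R,3R)-4-(4-hydroxy-3,5-dimethoxyphenyl)-2,3-dimethylbutyl]-3-methoxybenzene-1,2-diol | COc1cc(C[C@@H](C)[C@H](C)Cc2cc(OC)c(O)c(OC)c2)cc(O)c1O | target

## Step count and risks
Total step count: 9. Longest linear sequence: 6 (steps 1, 2, 3, 5, 8, 9).

Three steps most likely to fail:

Step 1 (alkylation with a secondary triflate: E2 to ethyl acrylate, triflate racemisation or a mismatched pairing could lower yield or dr). The fallback sets out from 1 and comes back at 5. Compound 1 is deprotonated with commercial LDA (THF, −78 °C) to the lithium (Z)-enolate of 1 F1. This is oxidatively homocoupled with anhydrous CuCl2 (−78 °C → rt), each α-carbon bonding anti to its own auxiliary benzyl group, to give (2S,3S)-1,4-bis[(R)-4-benzyl-2-oxooxazolidin-3-yl]-2,3-dimethylbutane-1,4-dione F2. After removal of the minor meso-type isomer, LiBH4/MeOH reduction releases both auxiliaries and delivers diol 5.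

Step 5 (mono-arylation of a ditosylate is statistical and relies on excess 6). The fallback sets out from 5 and comes back at 10. Diol 5 with SOCl2/Et3N (CH2Cl2, 0 °C) gives (5S,6S)-5,6-dimethyl-1,3,2-dioxathiepane 2-oxide F3. RuCl3 (cat.)/NaIO4 (MeCN/H2O) oxidises it to (5S,6S)-5,6-dimethyl-1,3,2-dioxathiepane 2,2-dioxide F4. Grignard reagent 9 with CuI (cat.) opens this cyclic sulfate once only, because the alkyl sulfate anion formed is not a leaving group, giving (2S,3R)-4-[4-(benzyloxy)-3,5-dimethoxyphenyl]-2,3-dimethylbutyl hydrogen sulfate F5 as its magnesium salt. Aqueous H2SO4/THF hydrolysis gives (2S,3R)-4-[4-(benzyloxy)-3,5-dimethoxyphenyl]-2,3-dimethylbutan-1-ol F6, and TsCl/pyridine converts it into 10.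

Step 8 (copper-catalysed coupling at a β,γ-branched primary tosylate with an electron-rich aryl Grignard may be slow or give S–O attack). The fallback reverses the polarity; it sets out from 10 and comes back at 16. Tosylate 10 with NaI in acetone (Finkelstein) gives 2-(benzyloxy)-5-[(2R,3S)-4-iodo-2,3-dimethylbutyl]-1,3-dimethoxybenzene F7. Zinc dust/LiCl in THF inserts to give [(2S,3R)-4-(4-(benzyloxy)-3,5-dimethoxyphenyl)-2,3-dimethylbutyl]zinc iodide F8. Negishi coupling of F8 with aryl bromide 14 (Pd(OAc)2/SPhos, THF, 50 °C) gives 16.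

## Further compounds
F1 | step 1 | lithium (Z)-enolate of 1 | C/C=C(\O[Li])N1[C@H](Cc2ccccc2)COC1=O
F2 | step 1 | (2S,3S)-1,4-bis[(R)-4-benzyl-2-oxooxazolidin-3-yl]-2,3-dimethylbutane-1,4-dione | O=C1OC[C@@H](Cc2ccccc2)N1C(=O)[C@@H](C)[C@H](C)C(=O)N1[C@H](Cc2ccccc2)COC1=O
F3 | step 5 | (5S,6S)-5,6-dimethyl-1,3,2-dioxathiepane 2-oxide | O=S1OC[C@@H](C)[C@H](C)CO1
F4 | step 5 | (5S,6S)-5,6-dimethyl-1,3,2-dioxathiepane 2,2-dioxide | O=S1(=O)OC[C@@H](C)[C@H](C)CO1
F5 | step 5 | (2S,3R)-4-[4-(benzyloxy)-3,5-dimethoxyphenyl]-2,3-dimethylbutyl hydrogen sulfate | OS(=O)(=O)OC[C@@H](C)[C@H](C)Cc1cc(OC)c(OCc2ccccc2)c(OC)c1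
F6 | step 5 | (2S,3R)-4-[4-(benzyloxy)-3,5-dimethoxyphenyl]-2,3-dimethylbutan-1-ol | OC[C@@H](C)[C@H](C)Cc1cc(OC)c(OCc2ccccc2)c(OC)c1
F7 | step 8 | 2-(benzyloxy)-5-[(2R,3S)-4-iodo-2,3-dimethylbutyl]-1,3-dimethoxybenzene | IC[C@@H](C)[C@H](C)Cc1cc(OC)c(OCc2ccccc2)c(OC)c1
F8 | step 8 | [(2S,3R)-4-(4-(benzyloxy)-3,5-dimethoxyphenyl)-2,3-dimethylbutyl]zinc iodide | I[Zn]C[C@@H](C)[C@H](C)Cc1cc(OC)c(OCc2ccccc2)c(OC)c1
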